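**The charges.** The four flasks differ in their amounts of substrate and free catalyst, and I reckon from the ratio of the two.

| flask | substrate | free catalyst | remark | time |
|---|---|---|---|---|
| midnight | 0.11 M | 7 mM | run made earlier |  |
| Tuesday's | 0.030 M | 4.0 mM |  | 8.0 min |
| Thursday's | 0.15 M | 2.5 mM |  | 8.0 min |
| Saturday's | 0.10 M | 7.0 mM |  | 8.0 min |
| Wednesday's | 0.15 M | 30 mM |  | 8.0 min |

- midnight (time / s: target / %, side product / %): 10.0: 0, 1; 15.0: 4, 0; 25.0: 9, 0; 40.0: 15, 0; 60.0: 17, 2; 80.0: 25, 2; 90.0: 27, 7

(scatter of a reading: 2 percentage points)

- a species is counted by the substrate in it: one side product counts as two
- what was read earlier has a scatter of 2 percentage points, one standard deviation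
- steps thought possible: substrate + free catalyst -> catalyst intermediate; catalyst intermediate -> free catalyst + target; substrate + target -> side product; free catalyst -> spent catalyst
- no earlier run changes the charge of free catalyst; that part of a forecast is a guess

1. all flasks from highest to lowest share of target in all that became target or side product, at 8.0 min (Tuesday's / Thursday's / Saturday's / Wednesday's)
2. the share of target in all that became target or side product of the flask you put first, at 8.0 min
3. the share of target in all that became target or side product of the flask you put last, at 8.0 min

**The load.** While catalyst intermediate stays small, target is made at a rate proportional to substrate times free catalyst, and side product forms at a rate proportional to substrate times target. Divided, substrate falls out and target over free catalyst stays. At a given fraction converted, target goes with the substrate charged, so I carry the load L, free catalyst charged over substrate charged: 20.0% in Wednesday's, 13.3% in Tuesday's, 7.00% in Saturday's, 1.67% in Thursday's.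

**Two extremes.** Suppose free catalyst keeps its charge C. Substrate then falls in a pseudo-first-order way, with half-life ln(2)/(kC), where k is the overall rate constant for making target from substrate and free catalyst. The midnight run reads 27% target at 90.0 s with 7 mM, so k is about 0.429 L mol⁻¹ s⁻¹, a reading with its scatter. That half-life is 0.899 min for Wednesday's, well inside 8.0 min, so Wednesday's sits near this extreme. Suppose instead free catalyst is lost early. Target then stops being made while substrate and target still meet, and the share keeps falling. Thursday's reckoned half-life of 10.8 min exceeds 8.0 min, so Thursday's leans this way. I commit to the order of L, Wednesday's highest and Thursday's lowest, and put no shares on it.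

**The forecast.** It gives Wednesday's > Tuesday's > Saturday's > Thursday's, with 90% first and 42% last. Its ground for the top: “Wednesday's flask has plenty of catalyst, so substrate is gone within a few minutes, before target can meet it”.

**The result.** The flasks come out as Wednesday's > Tuesday's > Saturday's > Thursday's, from 89.2% to 41.0%, which is the order of L.

    substrate + free catalyst → catalyst intermediate (k = 1.30 L mol⁻¹ s⁻¹)
    catalyst intermediate → free catalyst + target (k = 0.120 s⁻¹)
    substrate + target → side product (k = 0.0200 L mol⁻¹ s⁻¹)
    free catalyst → spent catalyst (k = 0.00510 s⁻¹)

**The race.** At a load of 20.0%, Wednesday's has a substrate half-life of 0.30 min by capture on free catalyst held at its charge, shorter than the 3.9 min half-life of target by the side product step at charged concentrations. The neighbour flask, Wednesday's with 0.051 M free catalyst, has a higher load of 34.0% and gives a target share of 94.5%.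

The earlier runs and the new flask stem from a simulated flask with made-up constants; scatter was added.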